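**Assumption:** C7, C8 and C9 denote the benzylic CH, the aryloxy-bearing CH and the CH2O carbon of the three-carbon bridge (the primed locants of the target name); ring A is the trioxygenated ring and ring B the guaiacyl ring.

## Retrosynthetic overview

1. Target ⇐ desilylation and enoate-to-enal redox adjustment (i-Bu2AlH, then MnO2) of a bis-silylated benzodioxane cinnamate; the tert-butyl cinnamate is the masked enal, installed early by Wittig olefination.
2. Benzodioxane (the only ring formed, closed after both stereocentres exist) ⇐ intramolecular palladium-catalysed aryl C–O coupling of the C7 hydroxyl with the ring A bromide; no bond to C7 or C8 is broken, so threo becomes trans.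
3. threo-(7S,8S) bromo diol ⇐ reductive auxiliary removal from an Evans syn aldol adduct; the key C7–C8 bond comes from the boron aldol of an (R)-oxazolidinone aryloxyacetyl imide (ring A) with a silyl-protected guaiacyl aldehyde (ring B).
4. Ring A imide ⇐ O-alkylation of a bromo-hydroxy-methoxybenzaldehyde (the bromine is the latent second ring oxygen), Wittig olefination, selective ester hydrolysis, N-acylation.

## Route

**Step 1**
Reactants: 1 5-bromovanillin (3-bromo-4-hydroxy-5-methoxybenzaldehyde)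
Product: 2 methyl 2-(2-bromo-4-formyl-6-methoxyphenoxy)acetate
Conditions: BrCH2CO2Me (1.2 equiv), K2CO3 (2 equiv), DMF, 50 °C
Reagents that add atoms: methyl bromoacetate, COC(=O)CBr
Why: Williamson ether synthesis of the acidic phenoxide with an activated primary bromide; the flanking Br and OMe fix the ring A oxygenation pattern unambiguously.

**Step 2**
Reactants: 2 methyl 2-(2-bromo-4-formyl-6-methoxyphenoxy)acetate
Product: 3 tert-butyl (E)-3-[3-bromo-5-methoxy-4-(2-methoxy-2-oxoethoxy)phenyl]prop-2-enoate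
Conditions: Ph3P=CHCO2t-Bu (1.2 equiv), toluene, 80 °C
Reagents that add atoms: tert-butyl (triphenylphosphoranylidene)acetate, CC(C)(C)OC(=O)C=P(c1ccccc1)(c1ccccc1)c1ccccc1
Why: Wittig olefination with a stabilised ylide gives the E-enoate and converts the aldehyde, which would compete in the later aldol, into a hindered ester that is inert to enolisation and borohydride.

**Step 3**
Reactants: 3 tert-butyl (E)-3-[3-bromo-5-methoxy-4-(2-methoxy-2-oxoethoxy)phenyl]prop-2-enoate
Product: 4 2-{2-bromo-4-[(E)-3-tert-butoxy-3-oxoprop-1-en-1-yl]-6-methoxyphenoxy}acetic acid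
Conditions: LiOH·H2O (1.2 equiv), THF/H2O 3:1, 0 °C; then 1 M HCl
Reagents that add atoms: lithium hydroxide, [Li+].[OH-]
Why: Chemoselective saponification, because the unhindered α-oxygen-activated methyl ester hydrolyses far faster than the tert-butyl enoate.

**Step 4**
Reactants: 4 2-{2-bromo-4-[(E)-3-tert-butoxy-3-oxoprop-1-en-1-yl]-6-methoxyphenoxy}acetic acid; 5 (R)-4-benzyl-1,3-oxazolidin-2-one
Product: 7 (R)-4-benzyl-3-(2-{2-bromo-4-[(E)-3-tert-butoxy-3-oxoprop-1-en-1-yl]-6-methoxyphenoxy}acetyl)-1,3-oxazolidin-2-one, via mixed pivalic anhydride 6 (not isolated)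
Conditions: PivCl (1.1 equiv), Et3N (2.5 equiv), THF, −20 °C; then LiCl, 5, −20 °C → rt
Reagents that add atoms: none
Why: N-acylation of the oxazolidinone through a mixed anhydride (LiCl/Et3N activation), with attack at the less hindered aryloxyacetyl carbonyl.

**Step 5**
Reactants: 8 vanillin (4-hydroxy-3-methoxybenzaldehyde)
Product: 9 3-methoxy-4-(triisopropylsilyloxy)benzaldehyde
Conditions: i-Pr3SiCl (1.1 equiv), imidazole (2 equiv), DMF, rt
Reagents that add atoms: chlorotriisopropylsilane, CC(C)[Si](Cl)(C(C)C)C(C)C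
Why: Imidazole-promoted phenol silylation gives a base-robust aryl silyl ether that survives boron enolate, hydride and carbonate conditions and is removed by fluoride at the end.

**Step 6**
Reactants: 7 (R)-4-benzyl-3-(2-{2-bromo-4-[(E)-3-tert-butoxy-3-oxoprop-1-en-1-yl]-6-methoxyphenoxy}acetyl)-1,3-oxazolidin-2-one; 9 3-methoxy-4-(triisopropylsilyloxy)benzaldehyde
Product: 12 (R)-4-benzyl-3-[(2R,3S)-2-{2-bromo-4-[(E)-3-tert-butoxy-3-oxoprop-1-en-1-yl]-6-methoxyphenoxy}-3-hydroxy-3-(3-methoxy-4-triisopropylsilyloxyphenyl)propanoyl]-1,3-oxazolidin-2-one, via boron Z-enolate 10 (not isolated), via boron aldolate 11 (not isolated)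
Conditions: Bu2BOTf (1.2 equiv), i-Pr2NEt (1.4 equiv), CH2Cl2, −78 → 0 °C; 9, −78 → 0 °C; then aq. NaH2PO4/Na2HPO4 (pH 7), MeOH, 30% H2O2, 0 °C
Reagents that add atoms: none
Why: Evans syn aldol in which the (Z)-dibutylboron enolate adds through a closed Zimmerman–Traxler chair on the face away from the benzyl group of the (R)-auxiliary, forming the C7–C8 bond and setting both stereocentres as the (2R,3S) syn adduct (C8 and C7, both S once the carbonyl is reduced).

**Step 7**
Reactants: 12 (R)-4-benzyl-3-[(2R,3S)-2-aryloxy-3-hydroxy-3-arylpropanoyl]-1,3-oxazolidin-2-one (as above)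
Product: 13 tert-butyl (E)-3-[3-bromo-4-{[(1S,2S)-1,3-dihydroxy-1-(3-methoxy-4-triisopropylsilyloxyphenyl)propan-2-yl]oxy}-5-methoxyphenyl]prop-2-enoate (threo diol)
Conditions: LiBH4 (2 equiv), MeOH (2 equiv), THF, 0 °C
Reagents that add atoms: none
Why: Reductive cleavage of the activated N-acyl oxazolidinone by borohydride at 0 °C leaves the tert-butyl enoate and aryl bromide alone and breaks no bond at a stereocentre (the C8 label changes from R to S only through CIP priorities).

**Step 8**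
Reactants: 13 threo diol (as above)
Product: 14 tert-butyl (E)-3-[3-bromo-4-{[(1S,2S)-1-hydroxy-1-(3-methoxy-4-triisopropylsilyloxyphenyl)-3-(triisopropylsilyloxy)propan-2-yl]oxy}-5-methoxyphenyl]prop-2-enoate
Conditions: i-Pr3SiCl (1.1 equiv), imidazole (2.5 equiv), CH2Cl2, 0 °C → rt
Reagents that add atoms: chlorotriisopropylsilane, CC(C)[Si](Cl)(C(C)C)C(C)C
Why: Sterically controlled silylation of the primary over the secondary benzylic hydroxyl blocks the competing six-membered closure through O9, and the bulky triisopropylsilyl group resists 1,3-migration under the basic conditions of the next step.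

**Step 9**
Reactants: 14 mono-silylated bromo alcohol (as above)
Product: 15 tert-butyl (E)-3-[(2S,3S)-8-methoxy-3-(3-methoxy-4-triisopropylsilyloxyphenyl)-2-(triisopropylsilyloxymethyl)-2,3-dihydro-1,4-benzodioxin-6-yl]prop-2-enoate
Conditions: Pd(OAc)2 (5 mol%), 2-(di-tert-butylphosphino)-1,1'-binaphthyl (6 mol%), Cs2CO3 (1.5 equiv), toluene, 70 °C
Reagents that add atoms: none
Why: Buchwald-type intramolecular palladium-catalysed C–O coupling (oxidative addition of zerovalent palladium into the aryl bromide, alkoxide binding, C–O reductive elimination) closes the dioxane ring; the C7–O and C8–O bonds are never broken, so the threo (7S,8S) ether becomes the trans (2S,3S) benzodioxane with retention.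

**Step 10**
Reactants: 15 benzodioxane tert-butyl enoate (as above)
Product: 16 (E)-3-[(2S,3S)-8-methoxy-3-(3-methoxy-4-triisopropylsilyloxyphenyl)-2-(triisopropylsilyloxymethyl)-2,3-dihydro-1,4-benzodioxin-6-yl]prop-2-en-1-ol
Conditions: i-Bu2AlH (3 equiv), CH2Cl2, −78 → −40 °C; aq. KNaC4H4O6 work-up
Reagents that add atoms: none
Why: 1,2-Reduction of the enoate by the electrophilic aluminium hydride gives the E-allylic alcohol without touching silyl ethers or the benzodioxane.

**Step 11**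
Reactants: 16 allylic alcohol (as above)
Product: 17 (E)-3-[(2S,3S)-8-methoxy-3-(3-methoxy-4-triisopropylsilyloxyphenyl)-2-(triisopropylsilyloxymethyl)-2,3-dihydro-1,4-benzodioxin-6-yl]prop-2-enal
Conditions: activated MnO2 (15 equiv), CH2Cl2, rt
Reagents that add atoms: none
Why: Chemoselective MnO2 oxidation of the cinnamyl alcohol, the only free hydroxyl, stops at the E-enal.

**Step 12**
Reactants: 17 bis-silylated enal (as above)
Product: 18 (7'S,8'S)-nocomtal, (E)-3-[(2S,3S)-3-(4-hydroxy-3-methoxyphenyl)-2-(hydroxymethyl)-8-methoxy-2,3-dihydro-1,4-benzodioxin-6-yl]prop-2-enal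
Conditions: Bu4NF (2.5 equiv), AcOH (2.5 equiv), THF, 0 °C → rt
Reagents that add atoms: none
Why: Fluoride-driven desilylation cleaves both silyl ethers, and the acetic acid buffer keeps the liberated phenol protonated so that neither the enal nor the benzylic C7–O bond is exposed to phenoxide.

## Compound list

1 | 5-bromovanillin | COc1cc(C=O)cc(Br)c1O | starting material
2 | methyl 2-(2-bromo-4-formyl-6-methoxyphenoxy)acetate | COC(=O)COc1c(Br)cc(C=O)cc1OC | intermediate
3 | tert-butyl (E)-3-[3-bromo-5-methoxy-4-(2-methoxy-2-oxoethoxy)phenyl]prop-2-enoate | COC(=O)COc1c(Br)cc(/C=C/C(=O)OC(C)(C)C)cc1OC | intermediate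
4 | 2-{2-bromo-4-[(E)-3-tert-butoxy-3-oxoprop-1-en-1-yl]-6-methoxyphenoxy}acetic acid | OC(=O)COc1c(Br)cc(/C=C/C(=O)OC(C)(C)C)cc1OC | intermediate
5 | (R)-4-benzyl-1,3-oxazolidin-2-one | O=C1OC[C@@H](Cc2ccccc2)N1 | starting material
6 | mixed pivalic anhydride of acid 4 | CC(C)(C)C(=O)OC(=O)COc1c(Br)cc(/C=C/C(=O)OC(C)(C)C)cc1OC | intermediate (not isolated)
7 | (R)-4-benzyl-3-(2-{2-bromo-4-[(E)-3-tert-butoxy-3-oxoprop-1-en-1-yl]-6-methoxyphenoxy}acetyl)-1,3-oxazolidin-2-one | O=C(COc1c(Br)cc(/C=C/C(=O)OC(C)(C)C)cc1OC)N1C(=O)OC[C@H]1Cc1ccccc1 | intermediate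
8 | vanillin | COc1cc(C=O)ccc1O | starting material
9 | 3-methoxy-4-(triisopropylsilyloxy)benzaldehyde | COc1cc(C=O)ccc1O[Si](C(C)C)(C(C)C)C(C)C | intermediate
10 | (Z)-dibutylboron enolate of imide 7 (boron on the enolate oxygen, cis to the aryloxy group) | CCCCB(CCCC)O/C(=C\Oc1c(Br)cc(/C=C/C(=O)OC(C)(C)C)cc1OC)N1C(=O)OC[C@H]1Cc1ccccc1 | intermediate (not isolated)
11 | dibutylboron aldolate of 12 (O-3 bound to BBu2, 2R,3S) | O=C([C@H](Oc1c(Br)cc(/C=C/C(=O)OC(C)(C)C)cc1OC)[C@@H](OB(CCCC)CCCC)c1ccc(O[Si](C(C)C)(C(C)C)C(C)C)c(OC)c1)N1C(=O)OC[C@H]1Cc1ccccc1 | intermediate (not isolated)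
12 | (R)-4-benzyl-3-[(2R,3S)-2-{2-bromo-4-[(E)-3-tert-butoxy-3-oxoprop-1-en-1-yl]-6-methoxyphenoxy}-3-hydroxy-3-(3-methoxy-4-triisopropylsilyloxyphenyl)propanoyl]-1,3-oxazolidin-2-one | O=C([C@H](Oc1c(Br)cc(/C=C/C(=O)OC(C)(C)C)cc1OC)[C@@H](O)c1ccc(O[Si](C(C)C)(C(C)C)C(C)C)c(OC)c1)N1C(=O)OC[C@H]1Cc1ccccc1 | intermediate
13 | tert-butyl (E)-3-[3-bromo-4-{[(1S,2S)-1,3-dihydroxy-1-(3-methoxy-4-triisopropylsilyloxyphenyl)propan-2-yl]oxy}-5-methoxyphenyl]prop-2-enoate | OC[C@H](Oc1c(Br)cc(/C=C/C(=O)OC(C)(C)C)cc1OC)[C@@H](O)c1ccc(O[Si](C(C)C)(C(C)C)C(C)C)c(OC)c1 | intermediate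
14 | tert-butyl (E)-3-[3-bromo-4-{[(1S,2S)-1-hydroxy-1-(3-methoxy-4-triisopropylsilyloxyphenyl)-3-(triisopropylsilyloxy)propan-2-yl]oxy}-5-methoxyphenyl]prop-2-enoate | CC(C)[Si](OC[C@H](Oc1c(Br)cc(/C=C/C(=O)OC(C)(C)C)cc1OC)[C@@H](O)c1ccc(O[Si](C(C)C)(C(C)C)C(C)C)c(OC)c1)(C(C)C)C(C)C | intermediate
15 | tert-butyl (E)-3-[(2S,3S)-8-methoxy-3-(3-methoxy-4-triisopropylsilyloxyphenyl)-2-(triisopropylsilyloxymethyl)-2,3-dihydro-1,4-benzodioxin-6-yl]prop-2-enoate | COc1cc([C@@H]2Oc3cc(/C=C/C(=O)OC(C)(C)C)cc(OC)c3O[C@H]2CO[Si](C(C)C)(C(C)C)C(C)C)ccc1O[Si](C(C)C)(C(C)C)C(C)C | intermediate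
16 | (E)-3-[(2S,3S)-8-methoxy-3-(3-methoxy-4-triisopropylsilyloxyphenyl)-2-(triisopropylsilyloxymethyl)-2,3-dihydro-1,4-benzodioxin-6-yl]prop-2-en-1-ol | COc1cc([C@@H]2Oc3cc(/C=C/CO)cc(OC)c3O[C@H]2CO[Si](C(C)C)(C(C)C)C(C)C)ccc1O[Si](C(C)C)(C(C)C)C(C)C | intermediate
17 | (E)-3-[(2S,3S)-8-methoxy-3-(3-methoxy-4-triisopropylsilyloxyphenyl)-2-(triisopropylsilyloxymethyl)-2,3-dihydro-1,4-benzodioxin-6-yl]prop-2-enal | COc1cc([C@@H]2Oc3cc(/C=C/C=O)cc(OC)c3O[C@H]2CO[Si](C(C)C)(C(C)C)C(C)C)ccc1O[Si](C(C)C)(C(C)C)C(C)C | intermediate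
18 | (7'S,8'S)-nocomtal, (E)-3-[(2S,3S)-3-(4-hydroxy-3-methoxyphenyl)-2-(hydroxymethyl)-8-methoxy-2,3-dihydro-1,4-benzodioxin-6-yl]prop-2-enal | COc1cc([C@@H]2Oc3cc(/C=C/C=O)cc(OC)c3O[C@H]2CO)ccc1O | target

## Step count and risk

Total steps: 12. Longest linear sequence: 11 steps (steps 1–4 and 6–12, from 5-bromovanillin); step 5 is a one-step side branch.

**Most likely to fail, in order:**

**Step 9 (palladium-catalysed ring closure).** The palladium alkoxide of a secondary benzylic alcohol can undergo β-hydride elimination (ketone plus debrominated arene), and reductive elimination on the electron-rich ring may be slow. The fallback sets out from 14 and comes back at 15. Miyaura borylation of 14 [B2pin2, Pd(dppf)Cl2, KOAc, dioxane, 80 °C] gives the aryl pinacol boronate F1. Oxidation with NaBO3·4H2O in THF/H2O at rt gives the ortho-hydroxy aryl ether F2. Catalytic TsOH·H2O in CH2Cl2 at rt then ionises the para-silyloxybenzylic alcohol, and the phenol captures the benzylic cation. Because C8 is untouched (S) and the closure is reversible, the thermodynamically preferred trans ring results, which is 15; any cis isomer would be removed by chromatography.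

**Step 6 (boron aldol).** The enolate carries an aryloxy group with two ortho substituents, so addition may be sluggish or the syn selectivity eroded. The fallback sets out from methyl ester 3 and aldehyde 9 and comes back at 13.
- The lithium enolate of 3 [LiN(SiMe3)2, THF, −78 °C] adds to 9 in a simple crossed ester aldol. This gives methyl 2-{2-bromo-4-[(E)-3-tert-butoxy-3-oxoprop-1-en-1-yl]-6-methoxyphenoxy}-3-hydroxy-3-(3-methoxy-4-triisopropylsilyloxyphenyl)propanoate F3 as a racemic syn/anti mixture.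
- Dess–Martin periodinane (CH2Cl2, rt) converts F3 into the configurationally labile β-keto ester F4.
- Asymmetric transfer hydrogenation with dynamic kinetic resolution [RuCl(p-cymene)[(R,R)-TsDPEN], HCO2H/Et3N 5:2, CH2Cl2, rt] is expected to give the syn (2R,3S)-hydroxy ester F5. The catalyst enantiomer is chosen by analogy with acetophenone reduction and should be confirmed on the first run.
- NaBH4 (THF/MeOH, 0 °C) reduces the activated α-aryloxy methyl ester in the presence of the tert-butyl enoate to give 13.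

**Step 12 (final desilylation).** The enal is exposed to fluoride, and a free phenoxide para to the benzylic C7–O bond could open the ring through a quinone methide. The fallback sets out from 16 and comes back at 18. Both silyl groups are removed at the allylic alcohol stage (Bu4NF/AcOH, THF, 0 °C → rt) to give the triol (E)-3-[(2S,3S)-3-(4-hydroxy-3-methoxyphenyl)-2-(hydroxymethyl)-8-methoxy-2,3-dihydro-1,4-benzodioxin-6-yl]prop-2-en-1-ol F6. Activated MnO2 in CH2Cl2/acetone at rt then oxidises only the cinnamyl alcohol, so the enal is formed last under neutral conditions, giving 18.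

## Further compounds

F1 | step 9 | tert-butyl (E)-3-[4-{[(1S,2S)-1-hydroxy-1-(3-methoxy-4-triisopropylsilyloxyphenyl)-3-(triisopropylsilyloxy)propan-2-yl]oxy}-3-methoxy-5-(4,4,5,5-tetramethyl-1,3,2-dioxaborolan-2-yl)phenyl]prop-2-enoate | CC(C)[Si](OC[C@H](Oc1c(B2OC(C)(C)C(C)(C)O2)cc(/C=C/C(=O)OC(C)(C)C)cc1OC)[C@@H](O)c1ccc(O[Si](C(C)C)(C(C)C)C(C)C)c(OC)c1)(C(C)C)C(C)C
F2 | step 9 | tert-butyl (E)-3-[3-hydroxy-4-{[(1S,2S)-1-hydroxy-1-(3-methoxy-4-triisopropylsilyloxyphenyl)-3-(triisopropylsilyloxy)propan-2-yl]oxy}-5-methoxyphenyl]prop-2-enoate | CC(C)[Si](OC[C@H](Oc1c(O)cc(/C=C/C(=O)OC(C)(C)C)cc1OC)[C@@H](O)c1ccc(O[Si](C(C)C)(C(C)C)C(C)C)c(OC)c1)(C(C)C)C(C)C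
F3 | step 6 | methyl 2-{2-bromo-4-[(E)-3-tert-butoxy-3-oxoprop-1-en-1-yl]-6-methoxyphenoxy}-3-hydroxy-3-(3-methoxy-4-triisopropylsilyloxyphenyl)propanoate (racemic syn/anti mixture) | COC(=O)C(Oc1c(Br)cc(/C=C/C(=O)OC(C)(C)C)cc1OC)C(O)c1ccc(O[Si](C(C)C)(C(C)C)C(C)C)c(OC)c1
F4 | step 6 | methyl 2-{2-bromo-4-[(E)-3-tert-butoxy-3-oxoprop-1-en-1-yl]-6-methoxyphenoxy}-3-(3-methoxy-4-triisopropylsilyloxyphenyl)-3-oxopropanoate (racemic, α-centre labile) | COC(=O)C(Oc1c(Br)cc(/C=C/C(=O)OC(C)(C)C)cc1OC)C(=O)c1ccc(O[Si](C(C)C)(C(C)C)C(C)C)c(OC)c1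
F5 | step 6 | methyl (2R,3S)-2-{2-bromo-4-[(E)-3-tert-butoxy-3-oxoprop-1-en-1-yl]-6-methoxyphenoxy}-3-hydroxy-3-(3-methoxy-4-triisopropylsilyloxyphenyl)propanoate | COC(=O)[C@H](Oc1c(Br)cc(/C=C/C(=O)OC(C)(C)C)cc1OC)[C@@H](O)c1ccc(O[Si](C(C)C)(C(C)C)C(C)C)c(OC)c1
F6 | step 12 | (E)-3-[(2S,3S)-3-(4-hydroxy-3-methoxyphenyl)-2-(hydroxymethyl)-8-methoxy-2,3-dihydro-1,4-benzodioxin-6-yl]prop-2-en-1-ol | COc1cc([C@@H]2Oc3cc(/C=C/CO)cc(OC)c3O[C@H]2CO)ccc1O
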